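The numbers in the tables are simulated from invented constants; noise was put on by code.

**Late J.** Late in a run, the question is what the J already made has become. Here are the flasks, the earlier readings and what is asked:

| flask | E | L | temperature | remark | time |
|---|---|---|---|---|---|
| Wednesday's | 2.2 M | 1.2 equiv | 100 °C | run made earlier |  |
| Thursday's | 0.75 M | 1.2 equiv | 100 °C | run made earlier |  |
| north-west | 1.5 M | 1.20 equiv |  | at 100 °C until 15 h, from then on at 80 °C | 50 h |
| north-east | 1.5 M | 0.300 equiv |  | at 80 °C throughout | 50 h |

| run | time / h | J / % | D / % |
|---|---|---|---|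
| Wednesday's | 0.667 | 2 | 0 |
| Wednesday's | 2.00 | 7 | 0 |
| Wednesday's | 4.00 | 9 | 0 |
| Wednesday's | 5.00 | 9 | 1 |
| Wednesday's | 8.00 | 15 | 0 |
| Wednesday's | 10.0 | 20 | 0 |
| Thursday's | 0.667 | 0 | 0 |
| Thursday's | 2.00 | 2 | 0 |
| Thursday's | 4.00 | 5 | 4 |
| Thursday's | 5.00 | 10 | 0 |
| Thursday's | 8.00 | 10 | 0 |
| Thursday's | 10.0 | 13 | 1 |

(readings scatter by 1.5 percentage points)

- the winner by share of J in all that became J or D; "neither" if no more than 2 percentage points parts them (north-west / north-east / neither)
- share of J in all that became J or D, north-west
- share of J in all that became J or D, north-east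

- the earlier runs do not show what temperature does; that part of a forecast is a guess

**The leak.** Suppose J passes into D by a first-order step with constant k (a consecutive reaction). While D is small, D/J ≈ k·a, where a is the mean age of J in the flask. J that grows steadily has a mean age of half the elapsed time, which replaces the curve by its mean. I take the last readings, at 10.0 h: Wednesday's gives J 20% and D 0%, Thursday's J 13% and D 1%. Pooled, they give k = 0.00606 /h, a weak reading against a scatter of 1.5 percentage points.

**Hot age.** Temperature is unseen, so I guess that an hour at 80 °C counts as a quarter of an hour at 100 °C. The mean hot age is then a, in hours at 100 °C. For north-west I treat J as made before the change at 15 h, which errs high, and get 16.2 h. North-east, growing steadily and cool throughout, gets 6.25 h, younger. The share of J (the selectivity) is 1/(1 + k·a), so north-west gets 91.0% and north-east 96.4%. My reckoning therefore picks north-east. An error in k changes that gap of 5.4 points, not which flask leads, and the pick holds as long as the gap stays above the margin of 2 points.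

**The forecast.** The forecast says neither, with 95% for north-west and 95% for north-east: “I expect no clear difference”.

**The result.** The winner is north-east, with 92.4% in north-west and 97.5% in north-east, and the flasks ran by this scheme:

    E + L → J, rate k1*[E]*[L]^0.5 (k = 0.0140 /M^0.5/h, Ea = 81.0 kJ/mol)
    L → Q (k = 0.0220 /h, Ea = 121 kJ/mol)
    J ⇌ D (K = 3.60, k = 0.00860 /h, Ea = 120 kJ/mol, ΔH = −90.0 kJ/mol)
    (constants at 100 °C)

In north-west, D 2.25% on J 27.4% gives D/J = 0.0821, where the k read from the earlier runs times the age 16.2 h gave 0.0982. That age is reckoned without L, so the reckoning gives 0.0982 again for a flask like north-west with 2.00 equiv of L. That flask holds J 34.4% and D 2.85%, a ratio of 0.0828 and a share of 92.3%.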